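## Retrosynthetic overview

1. Target 15 comes from the pentasilyl (2S)-flavanone 14 by global desilylation. Rings A and B are bought in; ring C is the only ring made.
2. Ring C is opened at C2–C3. The plan rests on C2 being a CH that carries O1 and aryl ring B and lies six atoms from C3 (C3–C4–C4a–C8a–O1–C2). It therefore maps onto the prochiral OCH2 of an O1 arylmethyl ether and is closed by enantioselective rhodium-carbene C–H insertion of diazoketone 13.
3. Diazoketone 13 comes from methyl ketone 11 by detrifluoroacetylative diazo transfer. The C6 carbinol chain comes from a prenyl group by Markovnikov hydration under cobalt/silane/O2, so no acid-promoted step meets the tertiary alcohol.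
4. The oxygen pattern of ring A is set on 2,4,6-trihydroxyacetophenone 1: C-prenylation, silylation of the para hydroxyl, Mitsunobu coupling of the less hindered ortho hydroxyl with benzylic alcohol 7 (from 3,4-dihydroxybenzaldehyde 5), then silylation of the last hydroxyl.

Key step: step 10

Assumption: the route is written for whichever enantiomer of Rh2(PTTL)4, dirhodium tetrakis[N-phthaloyl-tert-leucinate], delivers the (2S) product.

## Route

Step 1
Reactants: 1 2,4,6-trihydroxyacetophenone; 2 prenyl bromide (1-bromo-3-methylbut-2-ene)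
Product: 3 1-[2,4,6-trihydroxy-3-(3-methylbut-2-en-1-yl)phenyl]ethan-1-one
Conditions: DBU (1 equiv), THF, 0 °C to rt; 2 added slowly to 1 (1.5 equiv)
Reagents that add atoms: none
Why: C-alkylation of the ambident phloroacetophenone anion by an allylic bromide; the two free ring carbons of 1 are equivalent, so mono-C-prenylation can give only one constitutional isomer, and keeping 2 deficient should limit double alkylation.

Step 2
Reactants: 3 1-[2,4,6-trihydroxy-3-(3-methylbut-2-en-1-yl)phenyl]ethan-1-one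
Product: 4 1-[4-(tert-butyldimethylsilyloxy)-2,6-dihydroxy-3-(3-methylbut-2-en-1-yl)phenyl]ethan-1-one
Conditions: TBSCl (1.05 equiv), imidazole, CH2Cl2/DMF, −10 °C
Reagents that add atoms: tert-butyldimethylsilyl chloride, CC(C)(C)[Si](C)(C)Cl
Why: Selective O-silylation, because the 4-OH para to the acetyl group is the most acidic hydroxyl and the only one not held in a hydrogen bond to the carbonyl, so one equivalent of silyl chloride should take it first.

Step 3
Reactants: 5 3,4-dihydroxybenzaldehyde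
Product: 6 3,4-bis(tert-butyldimethylsilyloxy)benzaldehyde
Conditions: TBSCl (2.4 equiv), imidazole, DMF, rt
Reagents that add atoms: tert-butyldimethylsilyl chloride, CC(C)(C)[Si](C)(C)Cl
Why: Standard imidazole-promoted silylation of both catechol hydroxyls.

Step 4
Reactants: 6 3,4-bis(tert-butyldimethylsilyloxy)benzaldehyde
Product: 7 [3,4-bis(tert-butyldimethylsilyloxy)phenyl]methanol
Conditions: NaBH4, MeOH/THF, 0 °C
Reagents that add atoms: none
Why: Borohydride reduction of an aryl aldehyde to the benzylic alcohol, short and cold enough to leave the aryl silyl ethers in place.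

Step 5
Reactants: 4 1-[4-(tert-butyldimethylsilyloxy)-2,6-dihydroxy-3-(3-methylbut-2-en-1-yl)phenyl]ethan-1-one; 7 [3,4-bis(tert-butyldimethylsilyloxy)phenyl]methanol
Product: 8 1-[6-{[3,4-bis(tert-butyldimethylsilyloxy)phenyl]methoxy}-4-(tert-butyldimethylsilyloxy)-2-hydroxy-3-(3-methylbut-2-en-1-yl)phenyl]ethan-1-one
Conditions: PPh3, DIAD, THF, 0 °C to rt
Reagents that add atoms: none
Why: Mitsunobu etherification under neutral conditions that spare aryl silyl ethers; the 6-OH flanked by hydrogen should react in preference to the 2-OH wedged between acetyl and prenyl, and the remaining hydroxyl, then firmly chelated to the carbonyl, should resist a second alkylation.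

Step 6
Reactants: 8 1-[6-{[3,4-bis(tert-butyldimethylsilyloxy)phenyl]methoxy}-4-(tert-butyldimethylsilyloxy)-2-hydroxy-3-(3-methylbut-2-en-1-yl)phenyl]ethan-1-one
Product: 9 1-[6-{[3,4-bis(tert-butyldimethylsilyloxy)phenyl]methoxy}-2,4-bis(tert-butyldimethylsilyloxy)-3-(3-methylbut-2-en-1-yl)phenyl]ethan-1-one
Conditions: TBSOTf (1.3 equiv), 2,6-lutidine, CH2Cl2, −78 to 0 °C
Reagents that add atoms: tert-butyldimethylsilyl trifluoromethanesulfonate, CC(C)(C)[Si](C)(C)OS(=O)(=O)C(F)(F)F
Why: Silyl triflate silylation of a hindered, chelated phenol; the weak hindered base scavenges triflic acid so that the prenyl group is not protonated and the ketone is not enol-silylated.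

Step 7
Reactants: 9 1-[6-{[3,4-bis(tert-butyldimethylsilyloxy)phenyl]methoxy}-2,4-bis(tert-butyldimethylsilyloxy)-3-(3-methylbut-2-en-1-yl)phenyl]ethan-1-one
Product: 10 1-[6-{[3,4-bis(tert-butyldimethylsilyloxy)phenyl]methoxy}-2,4-bis(tert-butyldimethylsilyloxy)-3-(3-hydroxy-3-methylbutyl)phenyl]ethan-1-one
Conditions: Co(acac)2 (cat.), PhSiH3, O2 (1 atm), THF, rt
Reagents that add atoms: dioxygen, O=O
Why: Mukaiyama hydration by metal-hydride hydrogen-atom transfer; the hydrogen atom adds to the less substituted alkene carbon, the tertiary radical is trapped by O2 and the peroxide is reduced by the silane, which should give the Markovnikov tertiary alcohol without acid and without touching the aryl ketone, the benzylic ether or the silyl ethers.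

Step 8
Reactants: 10 1-[6-{[3,4-bis(tert-butyldimethylsilyloxy)phenyl]methoxy}-2,4-bis(tert-butyldimethylsilyloxy)-3-(3-hydroxy-3-methylbutyl)phenyl]ethan-1-one
Product: 11 1-[6-{[3,4-bis(tert-butyldimethylsilyloxy)phenyl]methoxy}-2,4-bis(tert-butyldimethylsilyloxy)-3-{3-methyl-3-(triethylsilyloxy)butyl}phenyl]ethan-1-one
Conditions: TESOTf, 2,6-lutidine, CH2Cl2, −78 to 0 °C
Reagents that add atoms: triethylsilyl trifluoromethanesulfonate, CC[Si](CC)(CC)OS(=O)(=O)C(F)(F)F
Why: Silyl triflate silylation of a tertiary alcohol, which masks the O–H bond from the amide base of step 9 and from carbene O–H insertion in step 10.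

Step 9
Reactants: 11 1-[6-{[3,4-bis(tert-butyldimethylsilyloxy)phenyl]methoxy}-2,4-bis(tert-butyldimethylsilyloxy)-3-{3-methyl-3-(triethylsilyloxy)butyl}phenyl]ethan-1-one
Product: 13 2-diazo-1-[6-{[3,4-bis(tert-butyldimethylsilyloxy)phenyl]methoxy}-2,4-bis(tert-butyldimethylsilyloxy)-3-{3-methyl-3-(triethylsilyloxy)butyl}phenyl]ethan-1-one, via trifluoroacetyl diketone 12 (not isolated)
Conditions: LiHMDS, THF, −78 °C; CF3CO2CH2CF3, −78 °C; aq. HCl quench; then MsN3, Et3N, H2O (1 equiv), MeCN, rt
Reagents that add atoms: methanesulfonyl azide, CS(=O)(=O)N=[N+]=[N-]; 2,2,2-trifluoroethyl trifluoroacetate, O=C(OCC(F)(F)F)C(F)(F)F (its CF3CO group is carried only in 12)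
Why: Detrifluoroacetylative Regitz-type diazo transfer; Claisen trifluoroacetylation of the lithium enolate at low temperature activates the methyl ketone as diketone 12, to which the sulfonyl azide transfers N2 with loss of the trifluoroacetyl group, conditions that aryl silyl ethers and the benzylic ether should tolerate.

Step 10
Reactants: 13 2-diazo-1-[6-{[3,4-bis(tert-butyldimethylsilyloxy)phenyl]methoxy}-2,4-bis(tert-butyldimethylsilyloxy)-3-{3-methyl-3-(triethylsilyloxy)butyl}phenyl]ethan-1-one
Product: 14 (2S)-2-[3,4-bis(tert-butyldimethylsilyloxy)phenyl]-5,7-bis(tert-butyldimethylsilyloxy)-6-{3-methyl-3-(triethylsilyloxy)butyl}-2,3-dihydro-4H-chromen-4-one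
Conditions: Rh2(PTTL)4 (2 mol%, enantiomer giving 14), 4 Å molecular sieves, toluene, 0 °C, slow addition of 13 at high dilution
Reagents that add atoms: none
Why: The dirhodium carboxylate expels N2 from 13 to give an electrophilic rhodium carbene at C3, which takes one of the two enantiotopic benzylic hydrogens of the O1–CH2Ar group through a concerted, hydride-transfer-like three-centre transition state and forms the C2–C3 bond. The closest known reaction type is the dirhodium-carboxylate-catalysed intramolecular C–H insertion of 2-alkoxyaryl diazoketones to chroman-4-ones. Ring C closes as a six-membered ring by 1,6-insertion through a six-membered cyclic transition state, the carbene carbon C3 reaching the C–H bond across C4, C4a, C8a and O1. The single stereocentre C2 is set by the chiral phthalimido-tert-leucinate pocket of the catalyst, which distinguishes the two enantiotopic hydrogens, no substrate stereocentre being involved. The step needs chemoselectivity for C–H insertion over oxonium-ylide formation at O1 followed by 1,2-shift to a 2-benzylbenzofuran-3-one; this is secured by the low basicity of the aryl ether oxygen conjugated to the ketone together with double activation of the C–H bond by O1 and the electron-rich aryl ring. The O5 substituent is a bulky silyl group with no α C–H bond, so the future C2–H is the only activated site within reach, and slow addition at high dilution should suppress carbene dimerisation.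

Step 11
Reactants: 14 (2S)-2-[3,4-bis(tert-butyldimethylsilyloxy)phenyl]-5,7-bis(tert-butyldimethylsilyloxy)-6-{3-methyl-3-(triethylsilyloxy)butyl}-2,3-dihydro-4H-chromen-4-one
Product: 15 (2S)-2-(3,4-dihydroxyphenyl)-5,7-dihydroxy-6-(3-hydroxy-3-methylbutyl)-2,3-dihydro-4H-chromen-4-one
Conditions: HF·pyridine, excess pyridine, THF, 0 °C to rt
Reagents that add atoms: none
Why: Buffered fluoride desilylation cleaves the four aryl Si–O bonds and the tertiary alkyl Si–O bond; no free phenoxide is present to trigger retro-oxa-Michael opening of ring C, so C2 should keep its configuration, and the medium is too weakly acidic to ionise the tertiary alcohol toward chroman formation.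

## Compound list

1 | 2,4,6-trihydroxyacetophenone | CC(=O)c1c(O)cc(O)cc1O | starting material
2 | prenyl bromide (1-bromo-3-methylbut-2-ene) | CC(C)=CCBr | starting material
3 | 1-[2,4,6-trihydroxy-3-(3-methylbut-2-en-1-yl)phenyl]ethan-1-one | CC(=O)c1c(O)cc(O)c(CC=C(C)C)c1O | intermediate
4 | 1-[4-(tert-butyldimethylsilyloxy)-2,6-dihydroxy-3-(3-methylbut-2-en-1-yl)phenyl]ethan-1-one | CC(=O)c1c(O)cc(O[Si](C)(C)C(C)(C)C)c(CC=C(C)C)c1O | intermediate
5 | 3,4-dihydroxybenzaldehyde | O=Cc1ccc(O)c(O)c1 | starting material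
6 | 3,4-bis(tert-butyldimethylsilyloxy)benzaldehyde | O=Cc1ccc(O[Si](C)(C)C(C)(C)C)c(O[Si](C)(C)C(C)(C)C)c1 | intermediate
7 | [3,4-bis(tert-butyldimethylsilyloxy)phenyl]methanol | OCc1ccc(O[Si](C)(C)C(C)(C)C)c(O[Si](C)(C)C(C)(C)C)c1 | intermediate
8 | 1-[6-{[3,4-bis(tert-butyldimethylsilyloxy)phenyl]methoxy}-4-(tert-butyldimethylsilyloxy)-2-hydroxy-3-(3-methylbut-2-en-1-yl)phenyl]ethan-1-one | CC(=O)c1c(OCc2ccc(O[Si](C)(C)C(C)(C)C)c(O[Si](C)(C)C(C)(C)C)c2)cc(O[Si](C)(C)C(C)(C)C)c(CC=C(C)C)c1O | intermediate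
9 | 1-[6-{[3,4-bis(tert-butyldimethylsilyloxy)phenyl]methoxy}-2,4-bis(tert-butyldimethylsilyloxy)-3-(3-methylbut-2-en-1-yl)phenyl]ethan-1-one | CC(=O)c1c(OCc2ccc(O[Si](C)(C)C(C)(C)C)c(O[Si](C)(C)C(C)(C)C)c2)cc(O[Si](C)(C)C(C)(C)C)c(CC=C(C)C)c1O[Si](C)(C)C(C)(C)C | intermediate
10 | 1-[6-{[3,4-bis(tert-butyldimethylsilyloxy)phenyl]methoxy}-2,4-bis(tert-butyldimethylsilyloxy)-3-(3-hydroxy-3-methylbutyl)phenyl]ethan-1-one | CC(=O)c1c(OCc2ccc(O[Si](C)(C)C(C)(C)C)c(O[Si](C)(C)C(C)(C)C)c2)cc(O[Si](C)(C)C(C)(C)C)c(CCC(C)(C)O)c1O[Si](C)(C)C(C)(C)C | intermediate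
11 | 1-[6-{[3,4-bis(tert-butyldimethylsilyloxy)phenyl]methoxy}-2,4-bis(tert-butyldimethylsilyloxy)-3-{3-methyl-3-(triethylsilyloxy)butyl}phenyl]ethan-1-one | CC(=O)c1c(OCc2ccc(O[Si](C)(C)C(C)(C)C)c(O[Si](C)(C)C(C)(C)C)c2)cc(O[Si](C)(C)C(C)(C)C)c(CCC(C)(C)O[Si](CC)(CC)CC)c1O[Si](C)(C)C(C)(C)C | intermediate
12 | 4,4,4-trifluoro-1-[6-{[3,4-bis(tert-butyldimethylsilyloxy)phenyl]methoxy}-2,4-bis(tert-butyldimethylsilyloxy)-3-{3-methyl-3-(triethylsilyloxy)butyl}phenyl]butane-1,3-dione | O=C(CC(=O)C(F)(F)F)c1c(OCc2ccc(O[Si](C)(C)C(C)(C)C)c(O[Si](C)(C)C(C)(C)C)c2)cc(O[Si](C)(C)C(C)(C)C)c(CCC(C)(C)O[Si](CC)(CC)CC)c1O[Si](C)(C)C(C)(C)C | intermediate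
13 | 2-diazo-1-[6-{[3,4-bis(tert-butyldimethylsilyloxy)phenyl]methoxy}-2,4-bis(tert-butyldimethylsilyloxy)-3-{3-methyl-3-(triethylsilyloxy)butyl}phenyl]ethan-1-one | CC(C)(O[Si](CC)(CC)CC)CCc1c(O[Si](C)(C)C(C)(C)C)cc(OCc2ccc(O[Si](C)(C)C(C)(C)C)c(O[Si](C)(C)C(C)(C)C)c2)c(C(=O)C=[N+]=[N-])c1O[Si](C)(C)C(C)(C)C | intermediate
14 | (2S)-2-[3,4-bis(tert-butyldimethylsilyloxy)phenyl]-5,7-bis(tert-butyldimethylsilyloxy)-6-{3-methyl-3-(triethylsilyloxy)butyl}-2,3-dihydro-4H-chromen-4-one | CC(C)(O[Si](CC)(CC)CC)CCc1c(O[Si](C)(C)C(C)(C)C)cc2c(c1O[Si](C)(C)C(C)(C)C)C(=O)C[C@@H](c1ccc(O[Si](C)(C)C(C)(C)C)c(O[Si](C)(C)C(C)(C)C)c1)O2 | intermediate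
15 | (2S)-2-(3,4-dihydroxyphenyl)-5,7-dihydroxy-6-(3-hydroxy-3-methylbutyl)-2,3-dihydro-4H-chromen-4-one | CC(C)(O)CCc1c(O)cc2c(c1O)C(=O)C[C@@H](c1ccc(O)c(O)c1)O2 | target

## Step count and risks

Total steps: 11. Longest linear sequence: 9 (steps 1, 2, 5, 6, 7, 8, 9, 10, 11 from compound 1); steps 3 and 4 make the side fragment 7.

Steps most likely to fail:

**Step 10 (key step).** The carbene may be diverted to oxonium-ylide formation at O1 with 1,2-benzyl shift, or the catalyst may discriminate poorly between the two enantiotopic benzylic hydrogens. The fallback sets out from 11 and returns at 14, closing ring C by conjugate addition instead of carbene insertion. Hydrogenolysis of 11 (H2, Pd/C, EtOAc) would remove the arylmethyl group and give 1-[2,4-bis(tert-butyldimethylsilyloxy)-6-hydroxy-3-{3-methyl-3-(triethylsilyloxy)butyl}phenyl]ethan-1-one F1. Condensation with N,N-dimethylformamide dimethyl acetal in warm toluene would give the (E)-3-(dimethylamino)-1-arylprop-2-en-1-one F2, which should cyclise with loss of dimethylamine under mild acid (PPTS, toluene) to 5,7-bis(tert-butyldimethylsilyloxy)-6-{3-methyl-3-(triethylsilyloxy)butyl}-4H-chromen-4-one F3. In parallel, commercial 4-bromobenzene-1,2-diol would be silylated (TBSCl, imidazole, DMF) to 4-bromo-1,2-bis(tert-butyldimethylsilyloxy)benzene F4 and converted by bromine–lithium exchange (n-BuLi, THF, −78 °C) and B(OiPr)3 quench into [3,4-bis(tert-butyldimethylsilyloxy)phenyl]boronic acid F5. Asymmetric conjugate addition of F5 to F3 under Pd(OCOCF3)2 and a chiral 4-tert-butyl-2-(pyridin-2-yl)-4,5-dihydrooxazole ligand (enantiomer chosen for 2S; NH4PF6, H2O, 1,2-dichloroethane, 60 °C), a known reaction class for chromones, should then give 14.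

**Step 5.** Site selection between the 2-OH and the 6-OH rests on sterics alone and may be incomplete, giving the regioisomeric ether. The fallback sets out from 4 and returns at 8, tying up the 2-OH with the neighbouring prenyl group before the coupling. Iodoetherification of 4 (I2, NaHCO3, MeCN, 0 °C) can engage only the 2-OH, since the other oxygen flanking the prenyl group is silylated, and should give the racemic 1-[5-(tert-butyldimethylsilyloxy)-7-hydroxy-3-iodo-2,2-dimethyl-3,4-dihydro-2H-chromen-8-yl]ethan-1-one F6. Mitsunobu coupling of its single free hydroxyl with 7 (PPh3, DIAD, THF) would give the 7-arylmethyl ether F7. Boord-type reductive elimination of the β-iodo ether (Zn, AcOH, EtOH, rt) would then reopen the chroman, restoring the prenyl group and the 2-OH, to give 8 with no regiochemical ambiguity.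

**Step 9.** The lithium enolate of 11 may suffer oxygen-to-oxygen silyl migration from the ortho silyl ether, or its trifluoroacetylation may be slow at the hindered ketone. The fallback sets out from 11 and returns at 13 without any metal enolate. Heating 11 with N,N-dimethylformamide dimethyl acetal would give the (E)-3-(dimethylamino)-1-arylprop-2-en-1-one F8. Treatment with MsN3 in MeCN should effect deformylative diazo transfer (azide–enaminone cycloaddition, then cycloreversion with loss of an N-sulfonylformamidine) and give 13.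

## Further compounds

F1 | step 10 | 1-[2,4-bis(tert-butyldimethylsilyloxy)-6-hydroxy-3-{3-methyl-3-(triethylsilyloxy)butyl}phenyl]ethan-1-one | CC(=O)c1c(O)cc(O[Si](C)(C)C(C)(C)C)c(CCC(C)(C)O[Si](CC)(CC)CC)c1O[Si](C)(C)C(C)(C)C
F2 | step 10 | (E)-3-(dimethylamino)-1-[2,4-bis(tert-butyldimethylsilyloxy)-6-hydroxy-3-{3-methyl-3-(triethylsilyloxy)butyl}phenyl]prop-2-en-1-one | CN(C)/C=C/C(=O)c1c(O)cc(O[Si](C)(C)C(C)(C)C)c(CCC(C)(C)O[Si](CC)(CC)CC)c1O[Si](C)(C)C(C)(C)C
F3 | step 10 | 5,7-bis(tert-butyldimethylsilyloxy)-6-{3-methyl-3-(triethylsilyloxy)butyl}-4H-chromen-4-one | O=c1ccoc2cc(O[Si](C)(C)C(C)(C)C)c(CCC(C)(C)O[Si](CC)(CC)CC)c(O[Si](C)(C)C(C)(C)C)c12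
F4 | step 10 | 4-bromo-1,2-bis(tert-butyldimethylsilyloxy)benzene | Brc1ccc(O[Si](C)(C)C(C)(C)C)c(O[Si](C)(C)C(C)(C)C)c1
F5 | step 10 | [3,4-bis(tert-butyldimethylsilyloxy)phenyl]boronic acid | OB(O)c1ccc(O[Si](C)(C)C(C)(C)C)c(O[Si](C)(C)C(C)(C)C)c1
F6 | step 5 | 1-[5-(tert-butyldimethylsilyloxy)-7-hydroxy-3-iodo-2,2-dimethyl-3,4-dihydro-2H-chromen-8-yl]ethan-1-one (racemic) | CC(=O)c1c(O)cc(O[Si](C)(C)C(C)(C)C)c2c1OC(C)(C)C(I)C2
F7 | step 5 | 1-[7-{[3,4-bis(tert-butyldimethylsilyloxy)phenyl]methoxy}-5-(tert-butyldimethylsilyloxy)-3-iodo-2,2-dimethyl-3,4-dihydro-2H-chromen-8-yl]ethan-1-one (racemic) | CC(=O)c1c(OCc3ccc(O[Si](C)(C)C(C)(C)C)c(O[Si](C)(C)C(C)(C)C)c3)cc(O[Si](C)(C)C(C)(C)C)c2c1OC(C)(C)C(I)C2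
F8 | step 9 | (E)-3-(dimethylamino)-1-[6-{[3,4-bis(tert-butyldimethylsilyloxy)phenyl]methoxy}-2,4-bis(tert-butyldimethylsilyloxy)-3-{3-methyl-3-(triethylsilyloxy)butyl}phenyl]prop-2-en-1-one | CN(C)/C=C/C(=O)c1c(OCc2ccc(O[Si](C)(C)C(C)(C)C)c(O[Si](C)(C)C(C)(C)C)c2)cc(O[Si](C)(C)C(C)(C)C)c(CCC(C)(C)O[Si](CC)(CC)CC)c1O[Si](C)(C)C(C)(C)C
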